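The numbers in the tables stem from a simulated flask with constants of no real substance; the scatter is artificial.

What is left over of the free catalyst after the impurity has bound its share is the number to watch. Take 21.2% for the flask: that is the surplus share, one minus the impurity charge over the catalyst charge. It is 60.6% for oak and −57.7% for larch, where the impurity outnumbers the catalyst.

| setting | oak | larch | flask |
|---|---|---|---|
| left-handed substrate | 0.098 M | 0.098 M | 0.098 M |
| right-handed substrate | 0.098 M | 0.098 M | 0.098 M |
| gas | 3.7 mM (held) | 3.7 mM (held) | 3.7 mM (held) |
| free catalyst | 4.4 mol% | 4.4 mol% | 4.4 mol% |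
| impurity | 1.7 mM | 6.8 mM | 3.4 mM |
| remark | run made earlier | run made earlier |  |
| time |  |  | 40 h |

- oak (time / h: left-handed product / %, right-handed product / %, left-handed substrate / %): 5.00: 8.5, 0.7, 40.9; 10.0: 14.9, 3.8, 34.0; 15.0: 19.4, 7.5, 28.6; 20.0: 21.5, 10.3, 22.6; 25.0: 24.4, 12.7, 20.1; 30.0: 26.3, 15.5, 15.2
- larch (time / h: left-handed product / %, right-handed product / %, left-handed substrate / %): 5.00: 5.0, 0.6, 44.9; 10.0: 6.1, 1.7, 43.0; 15.0: 6.1, 3.1, 41.5; 20.0: 6.8, 3.2, 41.9; 25.0: 5.9, 3.9, 42.8; 30.0: 5.1, 4.4, 41.3

(standard deviation of a reading: 0.5 percentage points)

- free catalyst is single-handed; left-handed substrate and right-handed substrate are mirror images of each other, charged as a racemate, each of them at the stated concentration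
- at the start none of reagent is dissolved
- candidate steps: gas <-> reagent; reagent + free catalyst + right-handed substrate -> free catalyst + right-handed product; left-handed product <-> right-handed product; reagent + free catalyst + left-handed substrate -> free catalyst + left-handed product; free catalyst + impurity -> spent catalyst
- an excess is the difference of the two amounts in percent of their sum
- an excess is below zero if the other one leads

1. excess of left-handed product over right-handed product in the product at 50 min
2. excess of left-handed product over right-handed product in the product at 40 h
3. part of the left-handed substrate and right-handed substrate charged together that has reacted at 40 h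

The larch readings fit that count: left-handed substrate reads 41.5% at 15.0 h and 41.3% at 30.0 h, a stall within the scatter. The dispute is over how soon the flask reaches its surplus share.

The first view, reckoned here, says at once. Between 15.0 h and 30.0 h, oak's left-handed substrate decays at a pseudo-first-order 0.0421 h⁻¹, read on a surplus of 60.6%. Scaled to the flask's surplus over 40 h, that leaves 27.8% of the pair charged as left-handed substrate.

The second view is the forecast's. Larch has no surplus, yet it made 5.0% of left-handed product by 5.00 h, so larch's catalyst is not bound at once. The forecast calls the flask's surplus “reached slowly”, puts left-handed substrate at 22.5%, and gives 75%, 21% and 32.6%, in the order asked.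

    gas ⇌ reagent, rate k1*(csat - [reagent]) (kL = 0.0656 min⁻¹)
    reagent + free catalyst + right-handed substrate → free catalyst + right-handed product (k = 9.93 M⁻² min⁻¹)
    left-handed product ⇌ right-handed product (k = 4.66 × 10⁻⁴ min⁻¹)
    reagent + free catalyst + left-handed substrate → free catalyst + left-handed product (k = 76.1 M⁻² min⁻¹)
    free catalyst + impurity → spent catalyst (k = 1.26 M⁻¹ min⁻¹)

The flask gives 75.1%, 20.0% and 32.7%, in the order asked, with left-handed substrate at 22.3%, less than the first view's 27.8%, on the side of the forecast. Integrating the binding step, the flask's ratio of impurity to free catalyst falls e-fold every 14.5 h, shorter than the 40 h run. The flask's free catalyst goes from 52.7% after 4.00 h to 22.3% after 40.0 h, close to the surplus share of 21.2%. The first view's region is the neighbour flask charged with 18 mol% of free catalyst: its surplus share is 80.7%, its e-fold time 0.929 h, and its free catalyst ends at 80.7%.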